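The route rests on opening the cyclohexane between the carbinol carbon C1 and the methyl-bearing carbon C6 (C2 carries the gem-dimethyl group). The HO–C1–C6–CH3 array, hydroxyl trans to methyl, is the retron of a reductive ketyl–olefin cyclization, in which a nucleophilic ketyl radical joins a carbonyl carbon to an unpolarized alkene carbon. In one operation SmI2 with a chiral ligand should turn an acyclic ω-vinyl ketone, (E)-13-chloro-6,6,10-trimethyltrideca-1,10-dien-7-one, into the ring with its tertiary alcohol and both stereocentres (6-exo-trig). The ketone is assembled by two alkylations; the dienyl butenolide is attached afterwards by carbomagnesiation of propargyl alcohol and a Stille coupling.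

Key step: step 7

Assumptions: The sense of induction of the chiral ligand in step 7 cannot be predicted; the antipode that gives the (1R,6S) product is to be chosen after a test run, and the route is written for that antipode. Compounds 1, 2, 7, 14, 18 and 19 are taken as commercially available.

Step 1
Reactants: 1 2-methylpropanenitrile; 2 5-bromopent-1-ene
Product: 4 2,2-dimethylhept-6-enenitrile, via 2-lithio-2-methylpropanenitrile 3 (not isolated)
Conditions: LiN(i-Pr)2, THF, −78 °C; then 2, −78 °C → rt
Reagents that add atoms: none
Why: Deprotonation gives a nitrile-stabilized tertiary carbanion that should be alkylated by the primary bromide in an SN2 reaction (nitrile anion alkylation); no stereocentre is formed.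

Step 2
Reactants: 4 2,2-dimethylhept-6-enenitrile
Product: 6 3,3-dimethyloct-7-en-2-one, via lithium ketimide 5 (not isolated)
Conditions: MeLi, Et2O, 0 °C → rt; then 2 M aq. HCl, rt
Reagents that add atoms: methyllithium [Li]C; water O
Why: Methyllithium should add once to the hindered nitrile to give an N-lithio ketimine that resists a second addition and is hydrolysed by aqueous acid to the methyl ketone (organolithium–nitrile ketone synthesis).

Step 3
Reactants: 7 4-methylpent-3-en-1-ol
Product: 8 5-chloro-2-methylpent-2-ene
Conditions: N-chlorosuccinimide, PPh3, CH2Cl2, 0 °C → rt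
Reagents that add atoms: N-chlorosuccinimide ClN1C(=O)CCC1=O
Why: Appel-type chlorination should convert the primary homoallylic alcohol into the chloride under neutral conditions that leave the trisubstituted alkene untouched.

Step 4
Reactants: 8 5-chloro-2-methylpent-2-ene
Product: 9 (2E)-5-chloro-2-methylpent-2-en-1-ol
Conditions: SeO2 (cat.), t-BuOOH, CH2Cl2, rt
Reagents that add atoms: tert-butyl hydroperoxide CC(C)(C)OO
Why: Riley allylic oxidation (ene reaction, then [2,3]-sigmatropic shift) hydroxylates the methyl group trans to the chain of a trisubstituted alkene, which fixes the E geometry of the later chain alkene.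

Step 5
Reactants: 9 (2E)-5-chloro-2-methylpent-2-en-1-ol
Product: 10 (2E)-1-bromo-5-chloro-2-methylpent-2-ene
Conditions: CBr4, PPh3, CH2Cl2, 0 °C
Reagents that add atoms: carbon tetrabromide BrC(Br)(Br)Br
Why: Appel bromination of the primary allylic alcohol should proceed by SN2 displacement without allylic transposition or loss of alkene geometry.

Step 6
Reactants: 6 3,3-dimethyloct-7-en-2-one (slight excess); 10 (2E)-1-bromo-5-chloro-2-methylpent-2-ene
Product: 12 (10E)-13-chloro-6,6,10-trimethyltrideca-1,10-dien-7-one, via lithium enolate 11 (not isolated)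
Conditions: LiN(i-Pr)2, THF, −78 °C; then 10, DMPU, −78 → −20 °C
Reagents that add atoms: none
Why: The ketone can enolize only towards its methyl group, so a single lithium enolate forms and should be C-alkylated by SN2 at the allylic bromide, which is far more reactive than the primary chloride (kinetic enolate alkylation).

Step 7
Reactants: 12 (10E)-13-chloro-6,6,10-trimethyltrideca-1,10-dien-7-one
Product: 13 (1R,6S)-1-[(3E)-6-chloro-3-methylhex-3-en-1-yl]-2,2,6-trimethylcyclohexan-1-ol
Conditions: SmI2 (2.5 equiv), chiral aminodiol ligand (1R,1'R)-2,2'-(benzylazanediyl)bis(1-phenylethan-1-ol) or its antipode (2.5 equiv, recovered), t-BuOH, THF, −20 °C → rt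
Reagents that add atoms: none
Why: Proposed new method: electron transfer from the ligated divalent samarium to the ketone should give a ketyl radical anion whose carbon (C7 of 12, later ring C1) adds to the internal carbon of the terminal vinyl group (C2 of 12, later ring C6), after which the exocyclic primary radical is reduced by a second SmI2 and protonated by t-BuOH to the methyl group; the closest known reaction types are the SmI2–HMPA reductive cyclization of unactivated olefinic ketones (racemic) and the enantioselective SmI2–chiral aminodiol ketyl–olefin cyclizations of keto esters, neither of which has been shown to give enantiocontrol with a simple dialkyl ketone and an unactivated alkene. The ring closes in the 6-exo-trig radical mode through a chair-like transition state, and the gem-dimethyl group next to the ketyl carbon favours closure (Thorpe–Ingold effect) while it blocks pinacol dimerization. The relative configuration, hydroxyl trans to the new methyl group, follows the anti preference that ketyl–olefin cyclizations show in general, the electron-rich O–Sm unit avoiding the alkene in the transition state. The absolute configuration (1R,6S) must come from the chiral aminodiolate held on the oxophilic trivalent samarium of the ketyl, which has a tertiary and a primary alkyl group on the ketyl carbon to tell apart. The step needs cyclization to outrun simple reduction of the ketyl and to leave the other sites alone: the chain alkene could only be reached in a 4-exo or 5-endo mode, and the primary chloride is not reduced by SmI2 at or below room temperature.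

Step 8
Reactants: 13 (1R,6S)-1-[(3E)-6-chloro-3-methylhex-3-en-1-yl]-2,2,6-trimethylcyclohexan-1-ol; 14 prop-2-yn-1-ol (1.2 equiv)
Product: 17 (1R,6S)-1-[(3E,7Z)-7-(hydroxymethyl)-8-iodo-3-methylocta-3,7-dien-1-yl]-2,2,6-trimethylcyclohexan-1-ol, via alkoxide Grignard reagent 15 (not isolated), via alkenylmagnesium species 16 (not isolated)
Conditions: 13, MeMgCl (1 equiv), THF, 0 °C; Mg, THF, reflux; then 14 pre-treated with MeMgCl (1 equiv), CuI (10 mol%), THF, rt; then I2 (1.1 equiv), −78 °C; aqueous work-up
Reagents that add atoms: iodine II
Why: The chloromagnesium alkoxide tolerates magnesium insertion into the primary C–Cl bond, and CuI-catalysed carbomagnesiation of the propargyl alkoxide should deliver the alkyl group to C2 anti to magnesium, which is held on C3 cis to the CH2O group in a five-membered chelate, so that iodinolysis gives the iodoalkene with iodine cis to the hydroxymethyl group (alkoxide-directed anti-carbomagnesiation of a propargylic alcohol).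

Step 9
Reactants: 18 4-bromofuran-2(5H)-one; 19 (E)-1,2-bis(tributylstannyl)ethene (3 equiv)
Product: 20 4-[(E)-2-(tributylstannyl)ethenyl]furan-2(5H)-one
Conditions: Pd2(dba)3 (cat.), P(2-furyl)3, THF, 50 °C
Reagents that add atoms: none
Why: Stille coupling of the activated β-bromo butenolide with excess distannane should stop after one coupling, because the remaining stannyl group then sits on an electron-poor diene, and it keeps the E geometry.

Step 10
Reactants: 17 (1R,6S)-1-[(3E,7Z)-7-(hydroxymethyl)-8-iodo-3-methylocta-3,7-dien-1-yl]-2,2,6-trimethylcyclohexan-1-ol; 20 4-[(E)-2-(tributylstannyl)ethenyl]furan-2(5H)-one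
Product: 21 4-[(1E,3Z,7E)-10-[(1R,6S)-1-hydroxy-2,2,6-trimethylcyclohexyl]-4-(hydroxymethyl)-8-methyldeca-1,3,7-trien-1-yl]furan-2(5H)-one
Conditions: Pd2(dba)3 (cat.), AsPh3, CuI (cat.), DMF, rt, dark
Reagents that add atoms: none
Why: Stille coupling should join the two sp2 carbons with retention of both alkene geometries under neutral conditions that spare the butenolide and the free hydroxyl groups.

Step 11
Reactants: 21 4-[(1E,3Z,7E)-10-[(1R,6S)-1-hydroxy-2,2,6-trimethylcyclohexyl]-4-(hydroxymethyl)-8-methyldeca-1,3,7-trien-1-yl]furan-2(5H)-one
Product: 22 [(2Z,4E)-2-{(3E)-6-[(1R,6S)-1-hydroxy-2,2,6-trimethylcyclohexyl]-4-methylhex-3-en-1-yl}-5-(5-oxo-2,5-dihydrofuran-3-yl)penta-2,4-dien-1-yl] acetate (target)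
Conditions: Ac2O, pyridine, CH2Cl2, 0 °C
Reagents that add atoms: acetic anhydride CC(=O)OC(C)=O
Why: Acetylation should be selective for the primary allylic hydroxyl, because the tertiary hydroxyl between a quaternary and a tertiary ring carbon is too hindered to be acylated under these conditions.

Compound list
1 | 2-methylpropanenitrile | CC(C)C#N | starting material
2 | 5-bromopent-1-ene | BrCCCC=C | starting material
3 | 2-lithio-2-methylpropanenitrile | [Li]C(C)(C)C#N | intermediate (not isolated)
4 | 2,2-dimethylhept-6-enenitrile | N#CC(C)(C)CCCC=C | intermediate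
5 | lithium ketimide (N-lithio-3,3-dimethyloct-7-en-2-imine) | [Li]N=C(C)C(C)(C)CCCC=C | intermediate (not isolated)
6 | 3,3-dimethyloct-7-en-2-one | CC(=O)C(C)(C)CCCC=C | intermediate
7 | 4-methylpent-3-en-1-ol | CC(C)=CCCO | starting material
8 | 5-chloro-2-methylpent-2-ene | CC(C)=CCCCl | intermediate
9 | (2E)-5-chloro-2-methylpent-2-en-1-ol | OC/C(C)=C/CCCl | intermediate
10 | (2E)-1-bromo-5-chloro-2-methylpent-2-ene | BrC/C(C)=C/CCCl | intermediate
11 | lithium enolate (lithium 3,3-dimethylocta-1,7-dien-2-olate) | [Li]OC(=C)C(C)(C)CCCC=C | intermediate (not isolated)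
12 | (10E)-13-chloro-6,6,10-trimethyltrideca-1,10-dien-7-one | C=CCCCC(C)(C)C(=O)CC/C(C)=C/CCCl | intermediate
13 | (1R,6S)-1-[(3E)-6-chloro-3-methylhex-3-en-1-yl]-2,2,6-trimethylcyclohexan-1-ol | ClCC/C=C(\C)CC[C@@]1(O)[C@@H](C)CCCC1(C)C | intermediate
14 | prop-2-yn-1-ol | C#CCO | starting material
15 | alkoxide Grignard reagent, [(3E)-6-[(1R,6S)-1-(chloromagnesiooxy)-2,2,6-trimethylcyclohexyl]-4-methylhex-3-en-1-yl]magnesium chloride | Cl[Mg]CC/C=C(\C)CC[C@@]1(O[Mg]Cl)[C@@H](C)CCCC1(C)C | intermediate (not isolated)
16 | alkenylmagnesium species, the (Z)-1-chloromagnesio alkene with both hydroxyls as chloromagnesium alkoxides | Cl[Mg]OC/C(=C\[Mg]Cl)CC/C=C(\C)CC[C@@]1(O[Mg]Cl)[C@@H](C)CCCC1(C)C | intermediate (not isolated)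
17 | (1R,6S)-1-[(3E,7Z)-7-(hydroxymethyl)-8-iodo-3-methylocta-3,7-dien-1-yl]-2,2,6-trimethylcyclohexan-1-ol | OC/C(=C\I)CC/C=C(\C)CC[C@@]1(O)[C@@H](C)CCCC1(C)C | intermediate
18 | 4-bromofuran-2(5H)-one | BrC1=CC(=O)OC1 | starting material
19 | (E)-1,2-bis(tributylstannyl)ethene | CCCC[Sn](CCCC)(CCCC)/C=C/[Sn](CCCC)(CCCC)CCCC | starting material
20 | 4-[(E)-2-(tributylstannyl)ethenyl]furan-2(5H)-one | CCCC[Sn](CCCC)(CCCC)/C=C/C1=CC(=O)OC1 | intermediate
21 | 4-[(1E,3Z,7E)-10-[(1R,6S)-1-hydroxy-2,2,6-trimethylcyclohexyl]-4-(hydroxymethyl)-8-methyldeca-1,3,7-trien-1-yl]furan-2(5H)-one | OC/C(=C\C=C\C1=CC(=O)OC1)CC/C=C(\C)CC[C@@]1(O)[C@@H](C)CCCC1(C)C | intermediate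
22 | [(2Z,4E)-2-{(3E)-6-[(1R,6S)-1-hydroxy-2,2,6-trimethylcyclohexyl]-4-methylhex-3-en-1-yl}-5-(5-oxo-2,5-dihydrofuran-3-yl)penta-2,4-dien-1-yl] acetate | CC(=O)OC/C(=C\C=C\C1=CC(=O)OC1)CC/C=C(\C)CC[C@@]1(O)[C@@H](C)CCCC1(C)C | target

Total step count: 11. Longest linear sequence: 8 steps (steps 3, 4, 5, 6, 7, 8, 10, 11).

Steps most likely to fail

Step 7 (Proposed new method). The chiral ligand may discriminate too weakly between the two faces of a ketyl that binds samarium through one oxygen only. The ketyl may also be reduced to the secondary alcohol before the 6-exo closure, and the gem-dimethyl group may erode the trans preference. The fallback sets out from 12 and uses the known achiral cyclization (SmI2, HMPA, t-BuOH, THF, 0 °C → rt), which should give the trans cyclohexanol as a racemate. This is 13 together with its enantiomer (1S,6R)-1-[(3E)-6-chloro-3-methylhex-3-en-1-yl]-2,2,6-trimethylcyclohexan-1-ol F1. Resolution by preparative chromatography on an amylose tris(3,5-dimethylphenylcarbamate) stationary phase would remove F1, and the route is rejoined at 13.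

Step 8. Magnesium insertion into the chloride may be incomplete, and the valuable Grignard reagent may be protonated by the acetylenic C–H instead of adding across the triple bond. Iodine may also trigger iodoetherification of the chain alkene by the tertiary alkoxide. The fallback sets out from 13 and replaces carbomagnesiation by a Negishi coupling:
- Finkelstein exchange (NaI, acetone, reflux) gives (1R,6S)-1-[(3E)-6-iodo-3-methylhex-3-en-1-yl]-2,2,6-trimethylcyclohexan-1-ol F2.
- Zinc insertion (Zn, LiCl, THF) gives the alkylzinc iodide [(3E)-6-[(1R,6S)-1-hydroxy-2,2,6-trimethylcyclohexyl]-4-methylhex-3-en-1-yl]zinc iodide F3, used without isolation; alkylzinc iodides tolerate hindered and allylic hydroxyl groups in fast couplings.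
- Separately, anti-addition of bromine to 14 (Br2, CH2Cl2, −20 °C) gives (E)-2,3-dibromoprop-2-en-1-ol F4.
- Stille coupling of the more accessible terminal C–Br bond of F4 with 20 gives 4-[(1E,3E)-4-bromo-5-hydroxypenta-1,3-dien-1-yl]furan-2(5H)-one F5.
- Negishi coupling of F3 with F5 (Pd(OAc)2, SPhos, THF, rt) should form the sp3–sp2 bond with retention of alkene geometry.

This comes back to the route at 21, so 17 and step 10 are bypassed.

Step 10. Transmetalation of the electron-poor dienylstannane may be slow, which would allow homocoupling of the iodide, protodestannylation, or isomerization of the light-sensitive triene. The fallback sets out from 17 and 18 and uses a Heck reaction in place of the Stille coupling. Compound 18 is coupled with tributyl(vinyl)stannane (Pd(PPh3)4, dioxane, 80 °C) to give 4-ethenylfuran-2(5H)-one F6. A Heck reaction of 17 with the terminal vinyl group of F6 (Pd(OAc)2, Ag2CO3, DMF, rt) should then give the E diene with retention of the iodoalkene geometry. This comes back to the route at 21.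

Further compounds
F1 | step 7 | (1S,6R)-1-[(3E)-6-chloro-3-methylhex-3-en-1-yl]-2,2,6-trimethylcyclohexan-1-ol | ClCC/C=C(\C)CC[C@]1(O)[C@H](C)CCCC1(C)C
F2 | step 8 | (1R,6S)-1-[(3E)-6-iodo-3-methylhex-3-en-1-yl]-2,2,6-trimethylcyclohexan-1-ol | ICC/C=C(\C)CC[C@@]1(O)[C@@H](C)CCCC1(C)C
F3 | step 8 | [(3E)-6-[(1R,6S)-1-hydroxy-2,2,6-trimethylcyclohexyl]-4-methylhex-3-en-1-yl]zinc iodide | I[Zn]CC/C=C(\C)CC[C@@]1(O)[C@@H](C)CCCC1(C)C
F4 | step 8 | (E)-2,3-dibromoprop-2-en-1-ol | OC/C(Br)=C\Br
F5 | step 8 | 4-[(1E,3E)-4-bromo-5-hydroxypenta-1,3-dien-1-yl]furan-2(5H)-one | OC/C(Br)=C\C=C\C1=CC(=O)OC1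
F6 | step 10 | 4-ethenylfuran-2(5H)-one | C=CC1=CC(=O)OC1
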